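**Plan**

Retrosynthetic cuts, in order: the C9–O acyl bond; C11=C13; the lactone O–C12 bond (back to a C8/C12 diol); C5–H (back to a C5 ketal); C3–C4 (opens ring A); C4=C5 (back to an ε-lactone); C10–O (Baeyer–Villiger, back to the cyclohexanone C5–C10); C7–C11 and C10–C1 (back to 2-methylcyclohexane-1,3-dione).
Enabling feature: ring A (O, C5, C4, C3, C2, C1, C10) is an unfunctionalised carbon bridge, and its only handle is the ether oxygen on C5. Raised to an exocyclic C5=C4 enol ether on ring B (O, C5, C6, C7, C8, C9, C10), that oxygen makes C4 the most easily oxidised site. C4 can then be bonded to C3 of a vinylsilane hung on C10, although both carbons are nucleophiles.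
Forward ring order: carbocycle C5–C10, ring B by oxygen insertion, ring A by anodic C3–C4 closure, γ-lactone by oxidative lactonisation; methylene and ester come last.
Stereochemistry: C10 and a sacrificial C5 carbinol come from a CBS desymmetrisation. C7, C8 and C9 are relayed from them (trans cuprate addition, anti Rubottom oxidation, hydroxyl-directed reduction). C4 comes from the (Z)-enol ether geometry and the only face the tether can reach, C5 is dictated by the bridge, and the acyl stereocentre is bought.

Key step: step 15

Remark: atoms keep the numbers of the target throughout (ring carbons C1–C10, lactone C11–C13, C14 on C10, C15 on C4). β is the face of ring B, or of its carbocyclic precursor, that carries the C10 arm (C1); α is the face that carries C14.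

**Step 1**
Reactants: 1 2-methylcyclohexane-1,3-dione; 2 3-bromo-1-(trimethylsilyl)prop-1-yne
Product: 3 2-methyl-2-[3-(trimethylsilyl)prop-2-yn-1-yl]cyclohexane-1,3-dione
Conditions: K2CO3, acetone, reflux
Reagents that add atoms: none
Why: C-alkylation of a cyclic 1,3-diketone enolate with a soft propargylic bromide should favour carbon over oxygen, and the aprotic carbonate conditions spare the C(sp)–Si bond and avoid retro-Claisen opening, so C1–C3 are installed and C10 becomes quaternary but still prochiral.

**Step 2**
Reactants: 3 2-methyl-2-[3-(trimethylsilyl)prop-2-yn-1-yl]cyclohexane-1,3-dione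
Product: 4 (2S,3S)-3-hydroxy-2-methyl-2-[3-(trimethylsilyl)prop-2-yn-1-yl]cyclohexan-1-one (C5 β-OH; C9 ketone)
Conditions: (R)-2-methyl-CBS-oxazaborolidine (20 mol %), catecholborane, toluene, −60 °C; aqueous work-up
Reagents that add atoms: none
Why: Corey–Bakshi–Shibata reduction used as a desymmetrisation of a 2,2-disubstituted 1,3-diketone, in which the (R)-catalyst should give the S carbinol (quaternary carbon as the large group) and hydride entry past the smaller methyl group selects the carbonyl that places OH cis to the arm, so C10 and the temporary C5 carbinol are set together and the minor diastereomer is removed by chromatography.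

**Step 3**
Reactants: 4 (2S,3S)-hydroxy ketone
Product: 5 (5S,6S)-1,5-bis(triethylsilyloxy)-6-methyl-6-[3-(trimethylsilyl)prop-2-yn-1-yl]cyclohex-1-ene (C5 β-OTES; C8=C9 silyl enol ether)
Conditions: Et3SiOTf (2.5 equiv), Et3N, CH2Cl2, 0 °C to rt
Reagents that add atoms: triethylsilyl triflate, CC[Si](CC)(CC)OS(=O)(=O)C(F)(F)F
Why: Soft enolisation and O-silylation with a silyl triflate and a tertiary amine protects the C5 hydroxyl and, because C10 is quaternary, can form only the C8=C9 silyl enol ether.

**Step 4**
Reactants: 5 bis(triethylsilyl) compound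
Product: 6 (5S,6S)-6-methyl-5-(triethylsilyloxy)-6-[3-(trimethylsilyl)prop-2-yn-1-yl]cyclohex-2-en-1-one (C7=C8 enone)
Conditions: Pd(OAc)2 (10 mol %), O2 (1 atm), DMSO, 45 °C
Reagents that add atoms: none
Why: Saegusa–Ito dehydrogenation, in which divalent palladium bonds to C8, β-hydride elimination from C7 gives the enone and O2 re-oxidises zerovalent palladium, while the hindered C5 silyl ether and the alkynylsilane are spectators.

**Step 5**
Reactants: 6 C7=C8 enone; 7 vinylmagnesium bromide
Product: 8 C7 α-vinyl C8=C9 trimethylsilyl enol ether (C5 β-OTES retained)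
Conditions: CH2=CHMgBr, CuBr·SMe2 (10 mol %), Me3SiCl, DMPU, THF, −78 °C
Reagents that add atoms: chlorotrimethylsilane, C[Si](C)(C)Cl
Why: Copper-catalysed, chlorosilane-accelerated conjugate addition, in which axial attack on the half-chair with C5–OTES pseudo-equatorial places the vinyl group trans to it (the usual 3,5-trans outcome of 5-substituted cyclohexenones), so C7 is set and the enolate is trapped regiospecifically.

**Step 6**
Reactants: 8 C7 α-vinyl silyl enol ether
Product: 10 C5 β,C8 β-dihydroxy C7 α-vinyl C9 ketone, via C8 trimethylsilyloxy ketone 9 (not isolated)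
Conditions: mCPBA (1.05 equiv), NaHCO3, CH2Cl2, −20 °C; then 1 M HCl, THF, rt
Reagents that add atoms: mCPBA, O=C(OO)c1cccc(Cl)c1
Why: Rubottom oxidation, in which the silyl enol ether is epoxidised far faster than the vinyl or alkynyl groups and from the face anti to the neighbouring C7 vinyl group, giving the equatorial C8 β-oxygen, and the acid work-up removes both O-silyl groups but not the C–Si bond.

**Step 7**
Reactants: 10 dihydroxy ketone
Product: 11 C5 β,C8 β,C9 α-triol
Conditions: Me4NBH(OAc)3, MeCN/AcOH, −30 to 0 °C
Reagents that add atoms: none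
Why: Evans–Saksena hydroxyl-directed reduction, in which acetate exchange with the axial C5 β-hydroxyl (reinforced by the C8 β-hydroxyl) ties the borohydride to the β face, so hydride is delivered there intramolecularly and C9–OH emerges α and equatorial, anti to C5–OH and trans to C8–OH.

**Step 8**
Reactants: 11 triol
Product: 12 C8,C9 butane-2,3-diacetal bearing the free C5 β-OH
Conditions: butane-2,3-dione, HC(OMe)3, camphorsulfonic acid (catalytic), MeOH, reflux
Reagents that add atoms: butane-2,3-dione, CC(=O)C(C)=O; trimethyl orthoformate, COC(OC)OC (source of the two methoxy groups, in exchange with the solvent)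
Why: Butane-2,3-diacetal formation is selective for trans-diequatorial vicinal diols (a chair dioxane with both methoxy groups axial through the anomeric effect, which fixes the two new acetal centres), so C8 and C9 are masked at once and the axial C5–OH, which has no partner, stays free.

**Step 9**
Reactants: 12 diacetal alcohol
Product: 14 C5,C12 diol, via C12 borabicyclononane adduct 13 (not isolated)
Conditions: 9-BBN, THF, 0 °C to rt; then NaBO3·4H2O, H2O, rt
Reagents that add atoms: sodium perborate, [Na+].[Na+].O[B-]1(O)OO[B-](O)(O)OO1; 9-BBN, B1C2CCCC1CCC2 (boron stays only in 13)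
Why: Anti-Markovnikov hydroboration–oxidation, in which 9-BBN reacts much faster with a monosubstituted alkene than with a silyl-capped internal alkyne and perborate oxidises the borane without the strong base that would cleave the alkynyl–Si bond.

**Step 10**
Reactants: 14 diol
Product: 15 C12 tert-butyldimethylsilyl ether bearing the free C5 β-OH
Conditions: TBSCl (1.1 equiv), imidazole, CH2Cl2, 0 °C
Reagents that add atoms: tert-butyldimethylsilyl chloride, CC(C)(C)[Si](C)(C)Cl
Why: Sterically controlled silylation, in which the primary C12 hydroxyl reacts far faster than the axial neopentyl-type C5 hydroxyl.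

**Step 11**
Reactants: 15 C5 alcohol
Product: 16 C5 ketone
Conditions: Dess–Martin periodinane, NaHCO3, CH2Cl2, rt
Reagents that add atoms: none
Why: Dess–Martin oxidation under buffered neutral conditions removes the sacrificial C5 stereocentre once its relay work is done, and no stereocentre can epimerise because C10 is quaternary and C6 is a methylene group.

**Step 12**
Reactants: 16 C5 ketone
Product: 17 ring B ε-lactone (oxepan-2-one) bearing the C10 alkynylsilane arm
Conditions: mCPBA (3 equiv), NaHCO3, CH2Cl2, rt
Reagents that add atoms: mCPBA, O=C(OO)c1cccc(Cl)c1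
Why: Baeyer–Villiger oxidation, in which the quaternary C10 migrates in preference to the C6 methylene and with retention of configuration, so the ring oxygen is inserted between C5 and C10 and ring B is formed while the alkynylsilane resists the peracid.

**Step 13**
Reactants: 17 alkynylsilane lactone
Product: 18 ring B ε-lactone bearing the C10 (Z)-vinylsilane arm
Conditions: H2 (1 atm), Pd/CaCO3 poisoned with Pb(OAc)2, quinoline, EtOAc, rt
Reagents that add atoms: none
Why: Lindlar semihydrogenation adds hydrogen syn to the silylalkyne and should give the (Z)-vinylsilane, placed after the peracid steps (which would epoxidise it) and before the low-valent titanium step (which would bind an alkyne).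

**Step 14**
Reactants: 18 vinylsilane lactone; 19 1,1-dibromoethane
Product: 20 (Z)-2-ethylidene oxepane (C5=C4 enol ether) bearing the C10 (Z)-vinylsilane arm
Conditions: TiCl4, TMEDA, Zn, PbCl2 (catalytic), CH3CHBr2, THF, 0 °C to rt; Et3N and aq K2CO3 work-up; basic alumina
Reagents that add atoms: none
Why: Takai–Utimoto alkylidenation, in which the ethylidene–titanium species from the geminal dibromide, Zn and TiCl4/TMEDA should convert the only carbonyl group present into the trisubstituted enol ether with the usual (Z) preference (methyl syn to the ring oxygen and away from C6), while acetals, silyl ether and the disubstituted vinylsilane are tolerated and the basic work-up keeps the double bond exocyclic.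

**Step 15**
Reactants: 20 (Z)-2-ethylidene oxepane
Product: 21 C5 methoxy bridged ketal (11-oxabicyclo[4.4.1]undec-3-ene core; cis C2=C3; C4 methyl set)
Conditions: reticulated vitreous carbon anode, Pt cathode, undivided cell, constant current (8 mA, 2.2 F/mol), 0.4 M LiClO4 in MeOH/CH2Cl2 (1:4), 2,6-lutidine, rt
Reagents that add atoms: methanol, CO
Why: Proposed new method: one-electron oxidation of the C5=C4 enol ether (the most electron-rich π system present, well below the vinylsilane, the acetals and the silyl ether) gives a radical cation whose C4 terminus is attacked by the silicon-bearing C3 of the vinylsilane; the β-silyl cation at C2 then hands Me3Si+ to methanol with retention to leave the cis C2=C3 alkene, and the pyramidal bridgehead C5 radical is oxidised once more and captured by methanol from the only open (exo) side. The closest known reaction type is the intramolecular anodic olefin coupling of enol ether radical cations with vinylsilanes and allylsilanes, established for five- and six-membered carbocycles with the tether on the enol ether carbon; new here are the seven-membered bridged ring and a tether that runs through the enol oxygen. Ring A closes 7-endo at the enol ether (C5 and C4 both end in the ring) and in the endocyclic mode at the vinylsilane (C2 and C3 both in the ring), a mode that only the (Z)-silane can reach. C4 is controlled by the (Z)-geometry of the enol ether (methyl syn to O, also the less crowded rotamer should the radical cation rotate) together with the arm on the β face of C10, which can reach only the β face of C4, and C5 is controlled by the bridge, which forces OMe exo. The step needs cyclisation to outrun methanol capture and allylic proton loss of the radical cation, which the 1,3-cis placement of the arm and C5 across the ring oxygen, the stiffening of ring B by the trans-fused diacetal, the low methanol content and the lutidine buffer are meant to secure.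

**Step 16**
Reactants: 21 C5 methoxy bridged ketal
Product: 22 C5 phenylthio bridged O,S-ketal
Conditions: PhSSiMe3 (1.2 equiv), Me3SiOTf (0.2 equiv), CH2Cl2, −78 to −40 °C; Et3N quench
Reagents that add atoms: (phenylthio)trimethylsilane, C[Si](C)(C)Sc1ccccc1
Why: Lewis acid O-to-S transketalisation (the reaction type that turns methyl glycosides into thioglycosides) is chosen over direct silane reduction because loss of methoxide would need a bridgehead oxocarbenium ion twisted like a trans-cycloheptene, whereas here the ketal can open at the ring C5–O bond, take up sulfur and re-close through an exocyclic thionium ion onto the C10 oxygen, the bridge again allowing only one C5 configuration.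

**Step 17**
Reactants: 22 bridged O,S-ketal
Product: 23 saturated bridged ether (C5 α-H; C1–C4 saturated)
Conditions: Raney Ni (W-2, excess), H2 (1 atm), EtOH, rt
Reagents that add atoms: none
Why: Raney nickel desulfurisation (as in the conversion of thioglycosides into anhydroalditols) proceeds through surface radicals that tolerate a bridgehead, hydrogen can arrive only exo so C5–H has the required configuration, and the same catalyst under H2 saturates the cis C2=C3 alkene.

**Step 18**
Reactants: 23 saturated bridged ether
Product: 24 C8 β,C9 α,C12-triol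
Conditions: CF3CO2H/H2O (9:1), 0 °C to rt
Reagents that add atoms: none
Why: Aqueous trifluoroacetic acid is the standard cleavage of butane-2,3-diacetals and also removes the primary silyl ether, while ionisation of the tertiary C10–O ether bond should be held back by the adjacent C9 oxygen.

**Step 19**
Reactants: 24 triol
Product: 26 C9 α-hydroxy 12,8-γ-lactone, via C12 lactol 25 (not isolated)
Conditions: TEMPO (20 mol %), PhI(OAc)2 (3 equiv), CH2Cl2, rt
Reagents that add atoms: none
Why: TEMPO/PhI(OAc)2 oxidative lactonisation of a 1,4-diol, in which the primary C12 alcohol is oxidised selectively, the aldehyde closes with C8–OH to the five-membered lactol faster than with C9–OH to a bridged six-membered one, and the lactol is oxidised on while the hindered secondary C9–OH is left.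

**Step 20**
Reactants: 26 hydroxy lactone; 27 N,N-dimethylmethyleneiminium iodide (Eschenmoser's salt)
Product: 28 C11 (dimethylaminomethyl) lactone (C11 epimers, of no consequence)
Conditions: LiN(i-Pr)2 (3 equiv), THF, −78 °C; then 27, −78 °C to rt
Reagents that add atoms: none
Why: Mannich alkylation of the lactone enolate with Eschenmoser's salt, run on the alkoxide–enolate dianion so that C9–OH needs no protecting group, any O-aminomethyl adduct being hydrolysed on work-up, and done before acylation so that no strong base meets the epimerisable acyl stereocentre.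

**Step 21**
Reactants: 28 Mannich base
Product: 30 C9 α-hydroxy α-methylene-γ-lactone, via C13 trimethylammonium iodide 29 (not isolated)
Conditions: MeI, THF/MeOH, rt; evaporate; then aq NaHCO3, CH2Cl2, rt
Reagents that add atoms: iodomethane, CI (the methyl group stays only in 29)
Why: Quaternisation followed by mild-base E1cB (Hofmann-type) elimination of trimethylamine is the standard way to unveil the C11=C13 methylene, and bicarbonate is too weak to trigger addition of C9–OH to it.

**Step 22**
Reactants: 30 hydroxy α-methylene lactone; 31 (R)-2-methylbutanoic acid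
Product: 32 target, (4S,5R,7R,8R,9S,10R)-5,10-epoxy-9-[(2R)-2-methylbutanoyloxy]germacr-11(13)-en-12,8-olide
Conditions: 31 (3 equiv), DCC, DMAP, CH2Cl2, 0 °C to rt
Reagents that add atoms: none
Why: Steglich esterification, in which acyl transfer through the acylpyridinium ion rather than a ketene should preserve the α-stereocentre of the acid (as in acylations of hindered secondary alcohols with 2-methylbutanoic acid derivatives), and the α-methylene lactone tolerates these conditions.

**Compound list**

1 | 2-methylcyclohexane-1,3-dione | CC1C(=O)CCCC1=O | starting material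
2 | 3-bromo-1-(trimethylsilyl)prop-1-yne | C[Si](C)(C)C#CCBr | starting material
3 | 2-methyl-2-[3-(trimethylsilyl)prop-2-yn-1-yl]cyclohexane-1,3-dione | CC1(CC#C[Si](C)(C)C)C(=O)CCCC1=O | intermediate
4 | (2S,3S)-3-hydroxy-2-methyl-2-[3-(trimethylsilyl)prop-2-yn-1-yl]cyclohexan-1-one | O[C@H]1CCCC(=O)[C@@]1(C)CC#C[Si](C)(C)C | intermediate
5 | (5S,6S)-1,5-bis(triethylsilyloxy)-6-methyl-6-[3-(trimethylsilyl)prop-2-yn-1-yl]cyclohex-1-ene | CC[Si](CC)(CC)O[C@H]1CCC=C(O[Si](CC)(CC)CC)[C@@]1(C)CC#C[Si](C)(C)C | intermediate
6 | (5S,6S)-6-methyl-5-(triethylsilyloxy)-6-[3-(trimethylsilyl)prop-2-yn-1-yl]cyclohex-2-en-1-one | CC[Si](CC)(CC)O[C@H]1CC=CC(=O)[C@@]1(C)CC#C[Si](C)(C)C | intermediate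
7 | vinylmagnesium bromide | C=C[Mg]Br | starting material
8 | C7 α-vinyl, C5 β-OTES, C8=C9 trimethylsilyl enol ether | CC[Si](CC)(CC)O[C@H]1C[C@H](C=C)C=C(O[Si](C)(C)C)[C@@]1(C)CC#C[Si](C)(C)C | intermediate
9 | C8 β-trimethylsilyloxy C9 ketone (C5 β-OTES, C7 α-vinyl) | CC[Si](CC)(CC)O[C@H]1C[C@H](C=C)[C@@H](O[Si](C)(C)C)C(=O)[C@@]1(C)CC#C[Si](C)(C)C | intermediate
10 | C5 β,C8 β-dihydroxy C7 α-vinyl C9 ketone | O[C@H]1C[C@H](C=C)[C@@H](O)C(=O)[C@@]1(C)CC#C[Si](C)(C)C | intermediate
11 | C5 β,C8 β,C9 α-triol (C7 α-vinyl) | O[C@H]1C[C@H](C=C)[C@@H](O)[C@H](O)[C@@]1(C)CC#C[Si](C)(C)C | intermediate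
12 | C8,C9 butane-2,3-diacetal, free C5 β-OH, C7 α-vinyl | O[C@H]1C[C@H](C=C)[C@H]2O[C@](C)(OC)[C@@](C)(OC)O[C@@H]2[C@@]1(C)CC#C[Si](C)(C)C | intermediate
13 | C12 B-alkyl-9-borabicyclo[3.3.1]nonane adduct of 12 | O[C@H]1C[C@H](CCB3C4CCCC3CCC4)[C@H]2O[C@](C)(OC)[C@@](C)(OC)O[C@@H]2[C@@]1(C)CC#C[Si](C)(C)C | intermediate
14 | C5,C12 diol (diacetal retained) | O[C@H]1C[C@H](CCO)[C@H]2O[C@](C)(OC)[C@@](C)(OC)O[C@@H]2[C@@]1(C)CC#C[Si](C)(C)C | intermediate
15 | C12 TBS ether, free C5 β-OH | O[C@H]1C[C@H](CCO[Si](C)(C)C(C)(C)C)[C@H]2O[C@](C)(OC)[C@@](C)(OC)O[C@@H]2[C@@]1(C)CC#C[Si](C)(C)C | intermediate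
16 | C5 ketone | O=C1C[C@H](CCO[Si](C)(C)C(C)(C)C)[C@H]2O[C@](C)(OC)[C@@](C)(OC)O[C@@H]2[C@@]1(C)CC#C[Si](C)(C)C | intermediate
17 | ring B ε-lactone, C10 alkynylsilane arm | O=C1C[C@H](CCO[Si](C)(C)C(C)(C)C)[C@H]2O[C@](C)(OC)[C@@](C)(OC)O[C@@H]2[C@@](C)(CC#C[Si](C)(C)C)O1 | intermediate
18 | ring B ε-lactone, C10 (Z)-vinylsilane arm | O=C1C[C@H](CCO[Si](C)(C)C(C)(C)C)[C@H]2O[C@](C)(OC)[C@@](C)(OC)O[C@@H]2[C@@](C)(C/C=C\[Si](C)(C)C)O1 | intermediate
19 | 1,1-dibromoethane | CC(Br)Br | starting material
20 | ring B (Z)-2-ethylidene oxepane, C10 (Z)-vinylsilane arm (key-step precursor) | C/C=C1/C[C@H](CCO[Si](C)(C)C(C)(C)C)[C@H]2O[C@](C)(OC)[C@@](C)(OC)O[C@@H]2[C@@](C)(C/C=C\[Si](C)(C)C)O1 | intermediate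
21 | C5 methoxy bridged ketal, cis C2=C3 (key-step product) | CO[C@@]12C[C@H](CCO[Si](C)(C)C(C)(C)C)[C@H]3O[C@](C)(OC)[C@@](C)(OC)O[C@@H]3[C@@](C)(C/C=C\[C@@H]1C)O2 | intermediate
22 | C5 phenylthio bridged O,S-ketal | c4ccccc4S[C@@]12C[C@H](CCO[Si](C)(C)C(C)(C)C)[C@H]3O[C@](C)(OC)[C@@](C)(OC)O[C@@H]3[C@@](C)(C/C=C\[C@@H]1C)O2 | intermediate
23 | saturated bridged ether (11-oxabicyclo[4.4.1]undecane core) | [C@@H]12C[C@H](CCO[Si](C)(C)C(C)(C)C)[C@H]3O[C@](C)(OC)[C@@](C)(OC)O[C@@H]3[C@@](C)(CCC[C@@H]1C)O2 | intermediate
24 | C8 β,C9 α,C12-triol of the bridged ether | [C@@H]12C[C@H](CCO)[C@@H](O)[C@H](O)[C@@](C)(CCC[C@@H]1C)O2 | intermediate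
25 | C12 lactol (C12 epimers) | C1C(O)O[C@@H]2[C@@H]1C[C@H]1O[C@](C)(CCC[C@@H]1C)[C@H]2O | intermediate
26 | C9 α-hydroxy 12,8-γ-lactone | C1C(=O)O[C@@H]2[C@@H]1C[C@H]1O[C@](C)(CCC[C@@H]1C)[C@H]2O | intermediate
27 | N,N-dimethylmethyleneiminium iodide | C=[N+](C)C.[I-] | starting material
28 | C11 (dimethylaminomethyl) lactone (C11 epimers) | CN(C)CC1C(=O)O[C@@H]2[C@@H]1C[C@H]1O[C@](C)(CCC[C@@H]1C)[C@H]2O | intermediate
29 | C13 trimethylammonium iodide | C[N+](C)(C)CC1C(=O)O[C@@H]2[C@@H]1C[C@H]1O[C@](C)(CCC[C@@H]1C)[C@H]2O.[I-] | intermediate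
30 | C9 α-hydroxy α-methylene-γ-lactone | C=C1C(=O)O[C@@H]2[C@@H]1C[C@H]1O[C@](C)(CCC[C@@H]1C)[C@H]2O | intermediate
31 | (R)-2-methylbutanoic acid | CC[C@@H](C)C(=O)O | starting material
32 | CNP0136059.1 | C=C1C(=O)O[C@@H]2[C@@H]1C[C@H]1O[C@](C)(CCC[C@@H]1C)[C@H]2OC(=O)[C@H](C)CC | target

**Step count**

Total step count: 22. Longest linear sequence: 22 (from 1).

**Steps most likely to fail**

Step 15. The seven-membered bridged closure may be slower than methanol capture or allylic proton loss of the radical cation, and rotation of the radical cation could erode the C4 selectivity. The fallback closes ring A by olefin metathesis at C2=C3 and uses only known chemistry.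
- It sets out from 17. Silver-catalysed protiodesilylation (AgNO3 catalytic, acetone/H2O) would give the terminal alkyne lactone F1.
- Semihydrogenation over Pd/CaCO3 poisoned with Pb(OAc)2 would give the C10 allyl lactone F2.
- Reductive acetylation (i-Bu2AlH, CH2Cl2, −78 °C; then Ac2O, pyridine, DMAP) would give the C5 acetoxy oxepane F3.
- BF3·OEt2-promoted addition of (E)-crotyltrimethylsilane to the monocyclic, unstrained oxocarbenium ion would give the C5 but-3-en-2-yl C10 allyl oxepane F4.
- Only the isomer with both alkenyl arms on the β face can undergo ring-closing metathesis with the second-generation Grubbs catalyst RuCl2(=CHPh)(PCy3)(SIMes) in refluxing CH2Cl2, which would give the bridged C2=C3 alkene F5.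
- Hydrogenation of F5 (H2, Pd/C, EtOAc) comes back to the route at 23.

Step 16. The exchange may stall at ring-opened mixed ketals, the C4 configuration may leak away through transient enol ether or vinyl sulfide formation, or the diacetal may be attacked. The fallback splits the exchange into an opening and a closure that are driven separately.
- It sets out from 21. EtSH and Zn(OTf)2 in CH2Cl2 would push the ketal fully to the ring-opened C10 hydroxy C5 bis(ethylthio)ketal F6.
- AgClO4, NaHCO3 and 4 Å molecular sieves in MeNO2 would then abstract one ethylthio group, and the C10 hydroxyl would close the thionium ion (hydroxy dithioketal cyclisation) to the bridged ethylthio O,S-ketal F7.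
- F7 is taken through the conditions of step 17 and comes back to the route at 23.

Step 14. Possible failures are low conversion of a lactone carbonyl, opening to a hydroxy ketone on work-up, migration of the double bond into ring B, and erosion of the (Z) geometry. The fallback replaces the metal alkylidene by a modified Julia olefination of the lactone.
- It sets out from 18. 2-(Ethylsulfonyl)-1,3-benzothiazole deprotonated with LiN(SiMe3)2 (THF, −78 °C) would add to the carbonyl group to give the C5 hemiketal sulfone F8.
- DBU in THF would then trigger the Smiles rearrangement and loss of sulfur dioxide and benzothiazolone, which comes back to the route at 20 after separation of the geometric isomers on basic alumina.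

**Further compounds**

F1 | step 15 | terminal alkyne lactone (C10 prop-2-ynyl analogue of 17) | O=C1C[C@H](CCO[Si](C)(C)C(C)(C)C)[C@H]2O[C@](C)(OC)[C@@](C)(OC)O[C@@H]2[C@@](C)(CC#C)O1
F2 | step 15 | C10 allyl lactone | O=C1C[C@H](CCO[Si](C)(C)C(C)(C)C)[C@H]2O[C@](C)(OC)[C@@](C)(OC)O[C@@H]2[C@@](C)(CC=C)O1
F3 | step 15 | C5 acetoxy oxepane (C5 epimers) | CC(=O)OC1C[C@H](CCO[Si](C)(C)C(C)(C)C)[C@H]2O[C@](C)(OC)[C@@](C)(OC)O[C@@H]2[C@@](C)(CC=C)O1
F4 | step 15 | C5 but-3-en-2-yl C10 allyl oxepane (C4 and C5 as in 23) | C=C[C@H](C)[C@H]1C[C@H](CCO[Si](C)(C)C(C)(C)C)[C@H]2O[C@](C)(OC)[C@@](C)(OC)O[C@@H]2[C@@](C)(CC=C)O1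
F5 | step 15 | bridged C2=C3 alkene (C5–H analogue of 21) | [C@@H]12C[C@H](CCO[Si](C)(C)C(C)(C)C)[C@H]3O[C@](C)(OC)[C@@](C)(OC)O[C@@H]3[C@@](C)(C/C=C\[C@@H]1C)O2
F6 | step 16 | ring-opened C10 hydroxy C5 bis(ethylthio)ketal | CCSC1(SCC)C[C@H](CCO[Si](C)(C)C(C)(C)C)[C@H]2O[C@](C)(OC)[C@@](C)(OC)O[C@@H]2[C@](C)(O)C/C=C\[C@@H]1C
F7 | step 16 | bridged ethylthio O,S-ketal | CCS[C@@]12C[C@H](CCO[Si](C)(C)C(C)(C)C)[C@H]3O[C@](C)(OC)[C@@](C)(OC)O[C@@H]3[C@@](C)(C/C=C\[C@@H]1C)O2
F8 | step 14 | C5 hemiketal sulfone (C4 and C5 epimers) | CC(S(=O)(=O)c1nc2ccccc2s1)C3(O)C[C@H](CCO[Si](C)(C)C(C)(C)C)[C@H]4O[C@](C)(OC)[C@@](C)(OC)O[C@@H]4[C@@](C)(C/C=C\[Si](C)(C)C)O3
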